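Time spent warm was my question: south, north-east, north-west and west carried one charge and differed in temperature.

| flask | starting material | second substrate | coupling partner | free catalyst | temperature | remark | time |
|---|---|---|---|---|---|---|---|
| eta | 0.70 M | 0.50 equiv | 0.50 equiv | 2.9 mol% | 15 °C | run made earlier |  |
| zeta | 1.4 M | 0.50 equiv | 0.25 equiv | 2.9 mol% | 45 °C | run made earlier |  |
| south | 1.4 M | 0.500 equiv | 0.500 equiv | 2.9 mol% | 20 °C |  | 2.0 h |
| north-east | 1.4 M | 0.500 equiv | 0.500 equiv | 2.9 mol% |  | at 70 °C until 80 min, from then on at 20 °C | 2.0 h |
| north-west | 1.4 M | 0.500 equiv | 0.500 equiv | 2.9 mol% | 70 °C |  | 2.0 h |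
| west | 1.4 M | 0.500 equiv | 0.500 equiv | 2.9 mol% | 45 °C |  | 2.0 h |

eta run (percent of the starting material charged)

| time / h | target / % | over-reaction product / % |
|---|---|---|
| 0.200 | 2.6 | 0.7 |
| 0.333 | 5.1 | 0 |
| 0.500 | 8.6 | 0.1 |
| 0.833 | 11.6 | 1.9 |
| 1.33 | 20.5 | 0.5 |
| 2.50 | 32.1 | 3.7 |

zeta run (percent of the starting material charged)

| time / min | target / % | over-reaction product / % |
|---|---|---|
| 4.00 | 11.4 | 1.6 |
| 12.0 | 18.3 | 1.8 |
| 20.0 | 18.8 | 3.3 |
| 25.0 | 16.5 | 1.2 |
| 40.0 | 15.3 | 3.7 |

(scatter of a reading: 1 percentage point)



1. the flask that comes out highest in share of target in all that became target or over-reaction product, or "all alike" when all lie within 1.5 percentage points (south / north-east / north-west / west / all alike)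
2. share of target in all that became target or over-reaction product, south
3. share of target in all that became target or over-reaction product, north-east
4. share of target in all that became target or over-reaction product, north-west
5. share of target in all that became target or over-reaction product, west

Zeta was the run to read first. Its target fell from 18.3% at 12.0 min to 15.3% at 40.0 min, while the sum of target and over-reaction product read 20.1% and then 19.0%, equal within the scatter of the readings. So formation in zeta had stopped by about 12.0 min, and what followed was drain. Zeta gave 0.384 h⁻¹ for the drain constant, the fall of ln c(target) per hour while the sum stays flat; this is a reading and carries the scatter.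

Dividing the drain rate by c(target) removes the clock. With a flat sum, the share of target is exp(−N), where the drain number N is the drain constant times the mean age of the target.

West matched zeta in temperature, but it held 0.500 equiv of coupling partner against 0.25 equiv, which is twice as much. So I let it form for twice as long; target made at a steady rate is on average half that period younger than the end. Its mean age was 1.80 h, so N was 0.691 and the share 50.1%.

Eta was still forming, so its mean age was half the elapsed time, and its last reading gave 0.0922 h⁻¹. Eta ran at 0.70 M of c(starting material), so the scale from eta to zeta is rough, but I carried it on to 1.26 h⁻¹ at 70 °C. That made north-west 8.07% and north-east, counted up to its change, 18.7%. South, taken with eta's constant, came to 91.2%, higher than the others.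

The forecast stood at 90% for south, 42% for north-east, 30% for north-west and 75% for west, and closed: “South should be highest”.

The flasks gave 85.6% for south, 7.17% for north-east, 1.97% for north-west and 44.9% for west.

    starting material + free catalyst ⇌ catalyst intermediate A (K = 9.60 M⁻¹, k = 0.290 M⁻¹ min⁻¹, Ea = 57.0 kJ mol⁻¹, ΔH = −50.0 kJ mol⁻¹)
    coupling partner + catalyst intermediate A → free catalyst + target (k = 22.0 M⁻¹ min⁻¹, Ea = 37.0 kJ mol⁻¹)
    free catalyst + target → free catalyst + over-reaction product (k = 0.130 M⁻¹ min⁻¹, Ea = 46.0 kJ mol⁻¹)
    coupling partner + catalyst intermediate B → free catalyst + second product (k = 0.700 M⁻¹ min⁻¹, Ea = 49.0 kJ mol⁻¹)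
    second substrate + free catalyst ⇌ catalyst intermediate B (K = 1.00 M⁻¹, k = 4.90 M⁻¹ min⁻¹, Ea = 59.0 kJ mol⁻¹, ΔH = 15.0 kJ mol⁻¹)
    (constants at 20 °C)

North-east had done half of its drain turnover by 0.337 h, earlier than its change at 80 min, and at the change it held 2.31% target beside 28.9% over-reaction product. West's share of 44.9% is a drain number of 0.801, more than the product of the 0.384 h⁻¹ read from zeta and my mean age of 1.80 h, which was 0.691.

(The runs are calculated with made-up constants; scatter was added.)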